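In a one-step world target climbs to its end value and stays there, but in birch the late readings of target lie below the early ones, so the thing to watch is how long target sits in the flask.

| flask | substrate | partner | remark | time |
|---|---|---|---|---|
| birch | 0.12 M | 1.05 equiv | run made earlier |  |
| cedar | 0.12 M | 1.6 equiv | run made earlier |  |
| winter | 0.12 M (fed, over 2.0 h) | 1.05 equiv | all else is in the flask from the start; the feed brings no volume worth counting | 3.0 h |
| autumn | 0.12 M | 1.05 equiv (fed, over 2.0 h) | all else is in the flask from the start; the feed brings no volume worth counting | 3.0 h |
| dawn | 0.12 M | 1.05 equiv | everything together at the start | 3.0 h |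

- birch (time / h: target / %, substrate / %): 0.250: 41, 12; 0.417: 41, 8; 0.833: 36, 1; 1.50: 37, 0; 3.00: 31, 2
- cedar (time / min: target / %, substrate / %): 1.33: 25, 52; 2.50: 39, 33; 5.00: 45, 15; 10.0: 51, 3; 20.0: 45, 3

(scatter of a reading: 2 percentage points)

- the best flask by amount of target, in percent of the substrate charged; "all alike" if 1.5 percentage points covers them all (winter / autumn / dawn / all alike)
- amount of target at the end, in percent of the substrate charged, winter
- amount of target at the end, in percent of the substrate charged, autumn
- amount of target at the end, in percent of the substrate charged, dawn



Birch is dawn's recipe, so I take its last reading, 31%, as my floor for the two fed flasks (semi-batch), and its first, 41%, as my ceiling. I hold the share of substrate going to target at birch's value. Between 0.417 h and 3.00 h target in birch fades at a read 0.108 h⁻¹, as a first-order guess. Birch is down to 12% of its substrate by 0.250 h, short against the feed of 2.0 h, so I let target form as the feed arrives. The youngest target is then 1.00 h old, which lowers the ceiling to 38.5%.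

The mean age of target at the end, the time 3.0 h less half the feed time, is 2.00 h. Putting that mean in place of the spread of ages gives 34.5% for each fed flask, a gain of 3.5 percentage points over birch's last reading, which stands in for dawn. Averaging the whole curve instead shifts this by 0.067 points, small beside the scatter of 2 points.

The forecast names winter, with 37% for winter, 33% for autumn and 33% for dawn, and says: “Feeding shortens target's ageing by about an hour”. Its winter lies in my bracket but higher than my figure, and its autumn lies lower than my figure.

Winter ends at 32.4%, autumn at 26.1% and dawn at 29.2%, so winter leads.

    substrate + partner → target (k = 0.0270 M⁻¹ s⁻¹)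
    substrate + partner → isomer of the product A (k = 0.0225 M⁻¹ s⁻¹)
    target ⇌ isomer of the product B (K = 0.828, k = 1.13 × 10⁻⁴ s⁻¹)
    substrate + target → side product (k = 0.00164 M⁻¹ s⁻¹)

Winter stands 3.2 points above dawn, against the 3.5 points reckoned from the mean age. Autumn's feed lasts as long, so I reckon it the same mean age, 2.00 h, and the same reckoning sets it 3.5 points above dawn, yet it ends 3.1 points below dawn. At 3.00 h autumn holds 17.3% of side product, each one counted as two, against 4.62% in winter.

(The runs are simulated for substances that don't exist, noise included.)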